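**Remark (assumptions):** germacrane numbering (C1–C15) is used for every intermediate. The ketoreductase is taken to be a panel enzyme found by screening for syn selectivity of the required sense; no specific enzyme can be named in advance.

## Analysis of the target

The target is a germacranolide: a ten-membered carbocycle (C1–C10) with a trans-fused α-methylene-γ-butyrolactone (oxygen on C6, C12 carbonyl, C11 on C7, exocyclic C13). It carries a free hydroxyl on C8, a methacrylate on C14 (on C10) and an acetate on C15 (on C4). Both ring alkenes, C1=C10 and C4=C5, are trisubstituted and hold their ring bonds cis (C9/C2 and C3/C6 on the same side). They are E by the sequence rules only because the oxygenated C14 and C15 outrank the ring carbons. The three stereocentres C6, C7 and C8 are contiguous and all R; H6 and H7 are trans, so C5 and C8 lie on opposite faces of the lactone. The sensitive groups are the α-methylene lactone and the methacrylate (Michael acceptors that tolerate neither strong base nor hydride), the allylic acetate, and the free 8-hydroxyl, which can translactonise onto C12 under base. The hard parts are closing a ten-membered ring, fixing two trisubstituted alkene geometries, building the O–C–O triad at C6–C8, and telling three hydroxyls apart. The route rests on C6–C7–C8 with the C11–C12 arm: taken out of the ring this is a 2-acylsuccinate whose C7 hydrogen, flanked by a C6 ketone and a C8 ester, epimerises freely, so C6 and C7 can be set together by dynamic kinetic resolution.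

## Retrosynthetic reasoning

**Acyl groups.** The methacrylate of 40 is cut first, giving diol 39. The primary allylic C14 hydroxyl is told from the hindered secondary C8 hydroxyl by acylation rate. Diol 39 comes from 38 by loss of both silyl groups. The C15 acetate of 38 is put on alcohol 37 while C14 and C8 are still silylated, so C14 and C15 never compete.

**C11–C13.** The exocyclic methylene of 36 is cut back to the saturated lactone 33. The forward step is a lactone enolate Mannich reaction and elimination. It needs strong base, so it is placed before every acylation, with C15 masked as the triethylsilyl ether.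

**C15 oxidation level.** Alcohol 32 is traced to acid 30 and allyl ester 29. C15 has to be an ester during ring closure because it activates the C4 carbanion. Its later reduction must spare the lactone, which is why it is released as an acid and reduced through a mixed anhydride.

**Ring closure at C4=C5.** Macrocycle 29 is opened to aldehyde phosphonate 28. A stabilised olefination puts the ester trans to C6, which is the ring-cis geometry the target needs. The C5 aldehyde is the protected carbon already present from the first step, and the closure creates no stereocentre. Closing at C1=C10 instead would need a phosphonate on C10, which the allyl transfer that sets C8 cannot deliver.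

**C3–C4.** Phosphonate 26 (and from it 27 and 28) comes from iodide 24 and phosphonoacetate 25 by alkylation. The new C4 centre is lost in the olefination, so its configuration is irrelevant.

**C8–C9 with C10=C1.** Iodide 24 goes back through 23 and 22 to homoallylic alcohol 21. That is cut at C8–C9 into aldehyde 11 and allylboronate 19, which carries boron on C1. The allyl transfer forms C8–C9, moves the alkene to C10=C1 with C9 and C2 cis, and transfers the C1 configuration to C8. One step therefore sets the third stereocentre and the first ring alkene.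

**Boronate 19.** The C1–C10 bond is cut to carbamate 16 and vinyl boronate 14 (lithiation–borylation). These come from 15 and from 12 via 13.

**C8 oxidation level.** Aldehyde 11 comes from alcohol 10, acid 9 and ester 7. A hydride reagent cannot tell the C8 ester from the lactone, so the ester is saponified (the lactone opens and recloses), the acid alone is reduced, and the alcohol is reoxidised.

**Key disconnection.** Lactone 7 is opened at O–C12 to the syn hydroxy diester 6. Removing the C6 hydride gives the achiral-at-equilibrium keto diester 5. Forward, an enzyme reduces one rapidly equilibrating enantiomer of 5, and the new hydroxyl lactonises; acid catalysis is added to complete the closure.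

**Keto diester 5.** C7–C11 is cut to β-keto ester 3 and bromoacetate 4. The ether bond of 3 is cut to chloride 1 and alcohol 2.

## Alternatives that were turned down

**Alternative 1:** Two-carbon ring expansion. The disconnection is the C6–C9 bond of a four-membered ring fused onto an eight-membered dienone. Forward, fluoride would free a C6 alkoxide and retro-aldol cleavage of the fusion bond would merge the two rings into the ten-membered 6,8-dione A1.
- For: no entropically disfavoured macrocyclisation is needed, and both ring-cis alkenes are inherited from an eight-membered ring where only cis is possible. On ring formation and alkene geometry this is stronger than the chosen route.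
- Against: A1 is achiral and lacks the C11–C12 arm. C7 would have to be alkylated, and then C6, C7 and C8 set in absolute and relative terms on a flexible β-diketone that is largely enolised. One of the two ketones is a conjugated enone, so 1,2- versus 1,4-reduction is a further problem, and transannular reactions are likely.
- Comparison: the chosen route gives up the easy ring formation but sets C6 and C7 on a small acyclic substrate in its third step, and C8 by reagent control.

**Alternative 2:** Chromium-mediated macrocyclisation at C5–C6. The disconnection is C5–C6 together with the lactone C–O bond. Forward, a C5 vinyl iodide would be activated by divalent chromium (CrCl2) with catalytic NiCl2 and add to a C6 aldehyde; acid work-up would close the lactone onto a C12 tert-butyl ester to give A2.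
- For: this is the best-precedented way to close ten-membered carbocycles, it tolerates esters and silyl ethers, and it forms ring and lactone in one operation. On ring-closure precedent it is stronger than the olefination chosen here.
- Against: C6 is created during the macrocyclisation under substrate control only, and the wrong epimer cannot give the trans-lactone. The C6 aldehyde has an epimerisable C7 next to it with a β-silyloxy group that can eliminate. A geometrically pure trisubstituted vinyl iodide and a separately built C7/C8 pair are required, and chromium is used in large excess.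
- Comparison: the chosen route fixes C6 and C7 before any ring is made, and its ring closure creates no stereocentre.

**Alternative 3:** Chiral-pool triad with olefination at C1=C10. The disconnection is C1=C10, with C6–C8 drawn from D-arabinose A4. Forward, a C10 phosphonoacetate carbanion (LiCl, amine base, high dilution) would add to a C1 aldehyde and close the ring to allyl ester A3.
- For: absolute configuration comes from the pool, and the C1 aldehyde is unbranched and not α-oxygenated, so it cannot epimerise during closure. On that point it is stronger than the chosen closure, whose aldehyde sits next to C6.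
- Against: A4 offers three C–O stereocentres where the target needs O–C–O. C7 must exchange oxygen for the acetic arm with stereocontrol, other oxygens must be removed, and the protecting-group traffic makes the sequence long. The phosphonoacetate must also be attached at C9 beside the C8 oxygen, where alkylation is slow and elimination competes.
- Comparison: the chosen route uses the same kind of ring closure but reaches the C6/C7 pair catalytically in three steps from achiral materials.

Key step: step 3

## Route

**Step 1**
Reactants: 1 methyl 4-chloro-3-oxobutanoate; 2 4-methoxybenzyl alcohol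
Product: 3 methyl 4-[(4-methoxybenzyl)oxy]-3-oxobutanoate
Conditions: NaH (2.2 equiv), THF, 0 °C to 23 °C; aq. NH4Cl
Reagents that add atoms: none
Why: Williamson-type SN2 displacement of the α-chloro ketone chloride by the benzylic alkoxide; the second equivalent of NaH holds the β-keto ester as its enolate, which protects the ester from transesterification.

**Step 2**
Reactants: 3 methyl 4-[(4-methoxybenzyl)oxy]-3-oxobutanoate; 4 methyl bromoacetate
Product: 5 dimethyl 2-{[(4-methoxybenzyl)oxy]acetyl}butanedioate (racemic)
Conditions: NaH (1.05 equiv), THF, 0 °C; then 4, 0 °C to 23 °C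
Reagents that add atoms: none
Why: C-alkylation of the β-keto ester enolate at the doubly activated carbon (C7) by SN2 on the α-bromo ester; one equivalent of base limits dialkylation, and the new centre is left racemic on purpose because it stays labile.

**Step 3**
Reactants: 5 dimethyl 2-{[(4-methoxybenzyl)oxy]acetyl}butanedioate (racemic)
Product: 7 methyl (2S,3S)-2-{[(4-methoxybenzyl)oxy]methyl}-5-oxooxolane-3-carboxylate, via syn hydroxy diester 6 (not isolated)
Conditions: ketoreductase (syn-selective panel enzyme), NADP+ (cat.), iPrOH (10% v/v), KH2PO4/K2HPO4 buffer pH 6.5, 30 °C; extraction; PPTS (cat.), toluene, 50 °C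
Reagents that add atoms: none
Why: The enantiomers of 5 interconvert through the enol at C7, which is acidic because it lies between the C6 ketone and the C8 ester, faster than the enzyme reduces the disfavoured one. The enzyme binds one enantiomer and delivers hydride from NADPH to one face of the C6 carbonyl, the cofactor being regenerated by oxidation of isopropanol, so C6 is set by facial selectivity and C7 by substrate selection; the result is the (S,S) syn hydroxy diester 6. The closest known reaction type is the ketoreductase dynamic kinetic resolution of α-substituted β-keto esters to syn β-hydroxy esters. After reduction C7 is flanked by an ester only and no longer epimerises, so the outcome is locked. The C6 hydroxyl then closes the lactone by 5-exo-trig acyl substitution on the C12 methyl ester; attack on the C8 ester would be a 4-exo closure and does not compete, and the acid catalyst only completes the closure. The syn relation places C5 and C8 trans on the ring, as in the target. The step needs enantioselectivity and syn diastereoselectivity from the enzyme, and a pH at which C7 racemises but neither ester hydrolyses.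

**Step 4**
Reactants: 7 methyl (2S,3S)-2-{[(4-methoxybenzyl)oxy]methyl}-5-oxooxolane-3-carboxylate
Product: 9 (2S,3S)-2-{[(4-methoxybenzyl)oxy]methyl}-5-oxooxolane-3-carboxylic acid, via dilithium hydroxy dicarboxylate 8 (not isolated)
Conditions: LiOH·H2O (3 equiv), THF/H2O, 0 °C; then 1 M HCl to pH 2, 23 °C
Reagents that add atoms: lithium hydroxide (supplies the carboxyl oxygen), [Li+].[OH-]
Why: Saponification hydrolyses the C8 ester and opens the lactone to 8, and acidification recloses the γ-lactone (5-exo); attack of hydroxide on the carbonyls is faster than C7 deprotonation at 0 °C, and the trans-lactone is the more stable isomer in any case.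

**Step 5**
Reactants: 9 (2S,3S)-2-{[(4-methoxybenzyl)oxy]methyl}-5-oxooxolane-3-carboxylic acid
Product: 10 (4R,5S)-4-(hydroxymethyl)-5-{[(4-methoxybenzyl)oxy]methyl}oxolan-2-one
Conditions: BH3·SMe2, THF, 0 °C to 23 °C; MeOH quench
Reagents that add atoms: none
Why: Borane reduces a carboxylic acid through its acyloxyborane much faster than it touches a lactone, the standard chemoselective reduction of paraconic acids.

**Step 6**
Reactants: 10 (4R,5S)-4-(hydroxymethyl)-5-{[(4-methoxybenzyl)oxy]methyl}oxolan-2-one
Product: 11 (2S,3S)-2-{[(4-methoxybenzyl)oxy]methyl}-5-oxooxolane-3-carbaldehyde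
Conditions: Dess–Martin periodinane, CH2Cl2, 0 °C to 23 °C
Reagents that add atoms: none
Why: Dess–Martin oxidation runs without base, which avoids E1cB opening of this β-acyloxy aldehyde and epimerisation at C7; the aldehyde is used crude.

**Step 7**
Reactants: 12 2-bromoprop-2-en-1-ol
Product: 13 [(2-bromoprop-2-en-1-yl)oxy](tert-butyl)diphenylsilane
Conditions: TBDPSCl, imidazole, CH2Cl2, 23 °C
Reagents that add atoms: tert-butyl(chloro)diphenylsilane, CC(C)(C)[Si](Cl)(c1ccccc1)c1ccccc1
Why: Imidazole-promoted silylation of a primary alcohol; the robust silyl ether protects C14 until the last stage.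

**Step 8**
Reactants: 13 [(2-bromoprop-2-en-1-yl)oxy](tert-butyl)diphenylsilane
Product: 14 tert-butyl(diphenyl){[2-(4,4,5,5-tetramethyl-1,3,2-dioxaborolan-2-yl)prop-2-en-1-yl]oxy}silane
Conditions: B2pin2, PdCl2(PPh3)2 (3 mol %), PPh3, KOPh, toluene, 50 °C
Reagents that add atoms: bis(pinacolato)diboron, CC1(C)OB(OC1(C)C)B1OC(C)(C)C(C)(C)O1
Why: Miyaura borylation of a 1-alkenyl bromide; the weak phenoxide base transmetallates the diboron reagent without promoting Suzuki coupling of the product.

**Step 9**
Reactants: 15 3-[(tert-butyldimethylsilyl)oxy]propan-1-ol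
Product: 16 3-[(tert-butyldimethylsilyl)oxy]propyl N,N-diisopropylcarbamate
Conditions: iPr2NCOCl, Et3N, CH2Cl2, reflux
Reagents that add atoms: N,N-diisopropylcarbamoyl chloride, CC(C)N(C(C)C)C(Cl)=O
Why: O-carbamoylation of a primary alcohol; the hindered carbamate directs and stabilises the α-lithiation of the next step.

**Step 10**
Reactants: 16 3-[(tert-butyldimethylsilyl)oxy]propyl N,N-diisopropylcarbamate; 14 tert-butyl(diphenyl){[2-(4,4,5,5-tetramethyl-1,3,2-dioxaborolan-2-yl)prop-2-en-1-yl]oxy}silane
Product: 19 tert-butyl{[(3R)-4-{[tert-butyl(diphenyl)silyl]oxymethyl}-3-(4,4,5,5-tetramethyl-1,3,2-dioxaborolan-2-yl)pent-4-en-1-yl]oxy}dimethylsilane, via lithiated carbamate 17 (not isolated), via boronate complex 18 (not isolated)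
Conditions: sBuLi, (−)-sparteine, Et2O, −78 °C, 5 h; 14, −78 °C; MgBr2·OEt2, −78 °C to reflux
Reagents that add atoms: none
Why: Hoppe sparteine-mediated deprotonation removes the pro-S hydrogen to give the configurationally stable 17; borylation with retention gives 18, and the MgBr2-promoted 1,2-metallate shift of the alkenyl group with inversion expels the carbamate (lithiation–borylation), so C1 of 19 is R.

**Step 11**
Reactants: 11 (2S,3S)-2-{[(4-methoxybenzyl)oxy]methyl}-5-oxooxolane-3-carbaldehyde; 19 the (3R)-allylboronate of step 10
Product: 21 (4R,5S)-4-[(1R,3E)-6-[(tert-butyldimethylsilyl)oxy]-3-{[(tert-butyldiphenylsilyl)oxy]methyl}-1-hydroxyhex-3-en-1-yl]-5-{[(4-methoxybenzyl)oxy]methyl}oxolan-2-one, via pinacol borate ester 20 (not isolated)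
Conditions: toluene, 4 Å molecular sieves, 23 °C to 40 °C; pH 7 buffer work-up
Reagents that add atoms: none
Why: Allylboration with an α-substituted allylboronate through a closed chair transition state: the pinacol ester and the C14 substituent on C10 push the C2 chain on C1 into the axial position, which gives the alkene with C9 and C2 cis, and with the aldehyde substituent equatorial the R configuration of C1 is transferred to C8 as R; the small intrinsic facial bias of 11 in a closed transition state is expected to be overridden by this reagent control.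

**Step 12**
Reactants: 21 the homoallylic alcohol of step 11
Product: 22 the C8 tert-butyldimethylsilyl ether of 21
Conditions: TBSOTf, 2,6-lutidine, CH2Cl2, −78 °C to 0 °C
Reagents that add atoms: tert-butyldimethylsilyl trifluoromethanesulfonate, CC(C)(C)[Si](C)(C)OS(=O)(=O)C(F)(F)F
Why: Silylation of a hindered secondary alcohol with a silyl triflate and a non-nucleophilic base; protecting C8 blocks its later oxidation and its translactonisation under base.

**Step 13**
Reactants: 22 the C8 tert-butyldimethylsilyl ether of 21
Product: 23 the C3 primary alcohol (22 without its C3 silyl group)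
Conditions: HF·pyridine, pyridine, THF, 0 °C
Reagents that add atoms: none
Why: Buffered HF·pyridine cleaves the unhindered primary tert-butyldimethylsilyl ether faster than the secondary one at C8 and the tert-butyldiphenylsilyl ether at C14 (steric differentiation of silyl ethers).

**Step 14**
Reactants: 23 the C3 primary alcohol
Product: 24 the C3 primary iodide
Conditions: I2, PPh3, imidazole, CH2Cl2, 0 °C
Reagents that add atoms: iodine, II
Why: Appel-type iodination (Garegg–Samuelsson conditions) of a primary alcohol by SN2 on the alkoxyphosphonium ion under nearly neutral conditions.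

**Step 15**
Reactants: 24 the C3 primary iodide; 25 allyl (diethoxyphosphoryl)acetate
Product: 26 the C4 phosphonoacetate (C3 alkylated allyl 2-(diethoxyphosphoryl)acetate, both C4 epimers)
Conditions: NaH, 25 (3 equiv), DMF, 0 °C; then 24, 50 °C
Reagents that add atoms: none
Why: SN2 alkylation of the sodium phosphonoacetate by a primary iodide; the excess of the stabilised anion suppresses dialkylation and it is too weak a base to enolise the lactone; the C4 configuration is irrelevant because C4 becomes sp2.

**Step 16**
Reactants: 26 the C4 phosphonoacetate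
Product: 27 the C5 primary alcohol
Conditions: DDQ, CH2Cl2/pH 7 buffer, 0 °C to 23 °C
Reagents that add atoms: none
Why: Oxidative cleavage of the 4-methoxybenzyl ether by hydride abstraction to the benzylic oxocarbenium ion and hydrolysis; silyl ethers, phosphonate and the isolated alkene are inert.

**Step 17**
Reactants: 27 the C5 primary alcohol
Product: 28 the C5 aldehyde
Conditions: Dess–Martin periodinane, CH2Cl2, 0 °C
Reagents that add atoms: none
Why: Dess–Martin oxidation gives the α-acyloxy aldehyde without base, so C6 keeps its configuration; the product is used at once.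

**Step 18**
Reactants: 28 the C5 aldehyde
Product: 29 the ten-membered allyl ester (ring-cis C1=C10 and C4=C5; C15 allyl ester; 6,12-lactone; C8 and C14 silyl ethers)
Conditions: LiCl, iPr2NEt, MeCN, 0.5 mM, slow addition, 23 °C to 40 °C
Reagents that add atoms: none
Why: Intramolecular Horner–Wadsworth–Emmons olefination under Masamune–Roush conditions: lithium chelation acidifies the phosphonoacetate so that an amine suffices, which spares the α-acyloxy aldehyde; the stabilised carbanion gives the enoate with the ester trans to C6, which is the ring-cis alkene and the less strained ring isomer, and high dilution favours the ring over oligomers.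

**Step 19**
Reactants: 29 the ten-membered allyl ester
Product: 30 the C15 carboxylic acid
Conditions: Pd(PPh3)4 (5 mol %), morpholine, THF, 0 °C to 23 °C
Reagents that add atoms: none
Why: Zerovalent palladium ionises the terminal allyl ester to a π-allyl complex that morpholine traps (Tsuji–Trost deallylation); the hindered, trisubstituted endocyclic allylic lactone should ionise far more slowly.

**Step 20**
Reactants: 30 the C15 carboxylic acid
Product: 32 the C15 allylic alcohol, via mixed carbonic anhydride 31 (not isolated)
Conditions: iBuOCOCl, N-methylmorpholine, THF, −15 °C; NaBH4, MeOH, −15 °C to 0 °C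
Reagents that add atoms: none
Why: Activation as the mixed carbonic anhydride followed by borohydride 1,2-reduction converts the acid into the alcohol at a temperature at which NaBH4 leaves the γ-lactone alone.

**Step 21**
Reactants: 32 the C15 allylic alcohol
Product: 33 the C15 triethylsilyl ether
Conditions: Et3SiCl, imidazole, CH2Cl2, 0 °C
Reagents that add atoms: chlorotriethylsilane, CC[Si](Cl)(CC)CC
Why: Silylation of the only free hydroxyl with the most labile of the three silyl groups, so that C15 can be released first later.

**Step 22**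
Reactants: 33 the C15 triethylsilyl ether
Product: 36 the α-methylene lactone, via Mannich base 34 (not isolated), via trimethylammonium iodide 35 (not isolated)
Conditions: LiN(SiMe3)2, THF, −78 °C; CH2=NMe2+ I−, −78 °C to 23 °C; MeI, MeOH, 23 °C; aq. NaHCO3, CH2Cl2, 23 °C
Reagents that add atoms: N,N-dimethylmethyleneiminium iodide (Eschenmoser's salt), C=[N+](C)C.[I-]
Why: Lactone enolate Mannich reaction with Eschenmoser's salt, N-methylation and E1cB loss of trimethylamine; C11 is the only acidic position in 33, and the configuration of the Mannich base is irrelevant because C11 becomes sp2.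

**Step 23**
Reactants: 36 the α-methylene lactone
Product: 37 the C15 alcohol
Conditions: PPTS, MeOH/CH2Cl2, 0 °C
Reagents that add atoms: none
Why: Acid-catalysed methanolysis removes the primary triethylsilyl ether much faster than the tert-butyldimethylsilyl and tert-butyldiphenylsilyl ethers, and mild acid does not add methanol to the methylene lactone.

**Step 24**
Reactants: 37 the C15 alcohol
Product: 38 the C15 acetate
Conditions: Ac2O, pyridine, DMAP (cat.), CH2Cl2, 0 °C
Reagents that add atoms: acetic anhydride, CC(=O)OC(C)=O
Why: DMAP-catalysed acetylation of the only free hydroxyl.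

**Step 25**
Reactants: 38 the C15 acetate
Product: 39 the 8,14-diol
Conditions: HF·pyridine, THF, 0 °C to 23 °C
Reagents that add atoms: none
Why: Fluoride-mediated cleavage of both remaining silyl ethers under acidic, non-basic conditions, which avoids translactonisation, acetate migration and oxa-Michael addition.

**Step 26**
Reactants: 39 the 8,14-diol
Product: 40 the target (CNP0313792.2)
Conditions: methacrylic anhydride (1.1 equiv), Et3N, DMAP (5 mol %), BHT (trace), CH2Cl2, −40 °C to −20 °C
Reagents that add atoms: methacrylic anhydride, C=C(C)C(=O)OC(=O)C(C)=C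
Why: Rate-selective acylation: the primary allylic C14 hydroxyl reacts well before the secondary C8 hydroxyl, which is hindered by the ring fusion, with a slight excess of anhydride at low temperature.

## Compound list

1 | methyl 4-chloro-3-oxobutanoate | COC(=O)CC(=O)CCl | starting material
2 | 4-methoxybenzyl alcohol | COc1ccc(CO)cc1 | starting material
3 | methyl 4-[(4-methoxybenzyl)oxy]-3-oxobutanoate | COC(=O)CC(=O)COCc1ccc(OC)cc1 | intermediate
4 | methyl bromoacetate | COC(=O)CBr | starting material
5 | dimethyl 2-{[(4-methoxybenzyl)oxy]acetyl}butanedioate (racemic, labile at C7) | COC(=O)CC(C(=O)OC)C(=O)COCc1ccc(OC)cc1 | intermediate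
6 | dimethyl (2S)-2-{(1S)-1-hydroxy-2-[(4-methoxybenzyl)oxy]ethyl}butanedioate (syn hydroxy diester, not isolated) | COC(=O)C[C@H](C(=O)OC)[C@H](O)COCc1ccc(OC)cc1 | intermediate
7 | methyl (2S,3S)-2-{[(4-methoxybenzyl)oxy]methyl}-5-oxooxolane-3-carboxylate | COc1ccc(COC[C@H]2OC(=O)C[C@@H]2C(=O)OC)cc1 | intermediate
8 | dilithium (2S)-2-{(1S)-1-hydroxy-2-[(4-methoxybenzyl)oxy]ethyl}butanedioate (not isolated) | [Li+].[Li+].[O-]C(=O)C[C@H](C([O-])=O)[C@H](O)COCc1ccc(OC)cc1 | intermediate
9 | (2S,3S)-2-{[(4-methoxybenzyl)oxy]methyl}-5-oxooxolane-3-carboxylic acid | COc1ccc(COC[C@H]2OC(=O)C[C@@H]2C(=O)O)cc1 | intermediate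
10 | (4R,5S)-4-(hydroxymethyl)-5-{[(4-methoxybenzyl)oxy]methyl}oxolan-2-one | COc1ccc(COC[C@H]2OC(=O)C[C@@H]2CO)cc1 | intermediate
11 | (2S,3S)-2-{[(4-methoxybenzyl)oxy]methyl}-5-oxooxolane-3-carbaldehyde | COc1ccc(COC[C@H]2OC(=O)C[C@@H]2C=O)cc1 | intermediate
12 | 2-bromoprop-2-en-1-ol | OCC(Br)=C | starting material
13 | [(2-bromoprop-2-en-1-yl)oxy](tert-butyl)diphenylsilane | C=C(Br)CO[Si](c1ccccc1)(c1ccccc1)C(C)(C)C | intermediate
14 | tert-butyl(diphenyl){[2-(4,4,5,5-tetramethyl-1,3,2-dioxaborolan-2-yl)prop-2-en-1-yl]oxy}silane | C=C(CO[Si](c1ccccc1)(c1ccccc1)C(C)(C)C)B1OC(C)(C)C(C)(C)O1 | intermediate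
15 | 3-[(tert-butyldimethylsilyl)oxy]propan-1-ol | OCCCO[Si](C)(C)C(C)(C)C | starting material
16 | 3-[(tert-butyldimethylsilyl)oxy]propyl N,N-diisopropylcarbamate | CC(C)N(C(C)C)C(=O)OCCCO[Si](C)(C)C(C)(C)C | intermediate
17 | (1S)-3-[(tert-butyldimethylsilyl)oxy]-1-lithiopropyl N,N-diisopropylcarbamate, as its (−)-sparteine complex (not isolated) | CC(C)N(C(C)C)C(=O)O[C@@H]([Li])CCO[Si](C)(C)C(C)(C)C | intermediate
18 | lithium boronate complex of 17 with 14, boron on C1 with retention (not isolated) | CC(C)N(C(C)C)C(=O)O[C@H](CCO[Si](C)(C)C(C)(C)C)[B-]1(OC(C)(C)C(C)(C)O1)C(=C)CO[Si](c1ccccc1)(c1ccccc1)C(C)(C)C.[Li+] | intermediate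
19 | tert-butyl{[(3R)-4-{[tert-butyl(diphenyl)silyl]oxymethyl}-3-(4,4,5,5-tetramethyl-1,3,2-dioxaborolan-2-yl)pent-4-en-1-yl]oxy}dimethylsilane (boron on C1, C9 as terminal methylene) | CC(C)(C)[Si](C)(C)OCC[C@@H](B1OC(C)(C)C(C)(C)O1)C(=C)CO[Si](c1ccccc1)(c1ccccc1)C(C)(C)C | intermediate
20 | pinacol borate ester of 21 at the C8 oxygen (not isolated) | COc1ccc(COC[C@H]2OC(=O)C[C@@H]2[C@H](OB3OC(C)(C)C(C)(C)O3)C/C(CO[Si](c3ccccc3)(c3ccccc3)C(C)(C)C)=C\CCO[Si](C)(C)C(C)(C)C)cc1 | intermediate
21 | (4R,5S)-4-[(1R,3E)-6-[(tert-butyldimethylsilyl)oxy]-3-{[(tert-butyldiphenylsilyl)oxy]methyl}-1-hydroxyhex-3-en-1-yl]-5-{[(4-methoxybenzyl)oxy]methyl}oxolan-2-one (C9 and C2 cis on C10=C1) | COc1ccc(COC[C@H]2OC(=O)C[C@@H]2[C@H](O)C/C(CO[Si](c3ccccc3)(c3ccccc3)C(C)(C)C)=C\CCO[Si](C)(C)C(C)(C)C)cc1 | intermediate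
22 | C8 tert-butyldimethylsilyl ether of 21 | COc1ccc(COC[C@H]2OC(=O)C[C@@H]2[C@H](O[Si](C)(C)C(C)(C)C)C/C(CO[Si](c3ccccc3)(c3ccccc3)C(C)(C)C)=C\CCO[Si](C)(C)C(C)(C)C)cc1 | intermediate
23 | C3 primary alcohol (22 without the C3 silyl group) | COc1ccc(COC[C@H]2OC(=O)C[C@@H]2[C@H](O[Si](C)(C)C(C)(C)C)C/C(CO[Si](c3ccccc3)(c3ccccc3)C(C)(C)C)=C\CCO)cc1 | intermediate
24 | C3 primary iodide | COc1ccc(COC[C@H]2OC(=O)C[C@@H]2[C@H](O[Si](C)(C)C(C)(C)C)C/C(CO[Si](c3ccccc3)(c3ccccc3)C(C)(C)C)=C\CCI)cc1 | intermediate
25 | allyl (diethoxyphosphoryl)acetate | C=CCOC(=O)CP(=O)(OCC)OCC | starting material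
26 | C4 phosphonoacetate: allyl 2-(diethoxyphosphoryl) ester alkylated at C4 by C3 of 24 (both C4 epimers) | COc1ccc(COC[C@H]2OC(=O)C[C@@H]2[C@H](O[Si](C)(C)C(C)(C)C)C/C(CO[Si](c3ccccc3)(c3ccccc3)C(C)(C)C)=C\CCC(C(=O)OCC=C)P(=O)(OCC)OCC)cc1 | intermediate
27 | C5 primary alcohol (26 without the 4-methoxybenzyl group) | OC[C@H]1OC(=O)C[C@@H]1[C@H](O[Si](C)(C)C(C)(C)C)C/C(CO[Si](c1ccccc1)(c1ccccc1)C(C)(C)C)=C\CCC(C(=O)OCC=C)P(=O)(OCC)OCC | intermediate
28 | C5 aldehyde | O=C[C@H]1OC(=O)C[C@@H]1[C@H](O[Si](C)(C)C(C)(C)C)C/C(CO[Si](c1ccccc1)(c1ccccc1)C(C)(C)C)=C\CCC(C(=O)OCC=C)P(=O)(OCC)OCC | intermediate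
29 | ten-membered allyl ester: ring-cis C1=C10 and C4=C5 (both E), C15 allyl ester, 6,12-lactone, C8 tert-butyldimethylsilyl ether, C14 tert-butyldiphenylsilyl ether, C6/C7/C8 as in the target | CC(C)(C)[Si](OC/C1=C/CC/C(C(=O)OCC=C)=C\[C@H]2OC(=O)C[C@@H]2[C@H](O[Si](C)(C)C(C)(C)C)C1)(c1ccccc1)c1ccccc1 | intermediate
30 | C15 carboxylic acid of 29 | CC(C)(C)[Si](OC/C1=C/CC/C(C(=O)O)=C\[C@H]2OC(=O)C[C@@H]2[C@H](O[Si](C)(C)C(C)(C)C)C1)(c1ccccc1)c1ccccc1 | intermediate
31 | mixed isobutyl carbonic anhydride of 30 (not isolated) | CC(C)(C)[Si](OC/C1=C/CC/C(C(=O)OC(=O)OCC(C)C)=C\[C@H]2OC(=O)C[C@@H]2[C@H](O[Si](C)(C)C(C)(C)C)C1)(c1ccccc1)c1ccccc1 | intermediate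
32 | C15 allylic alcohol | CC(C)(C)[Si](OC/C1=C/CC/C(CO)=C\[C@H]2OC(=O)C[C@@H]2[C@H](O[Si](C)(C)C(C)(C)C)C1)(c1ccccc1)c1ccccc1 | intermediate
33 | C15 triethylsilyl ether | CC(C)(C)[Si](OC/C1=C/CC/C(CO[Si](CC)(CC)CC)=C\[C@H]2OC(=O)C[C@@H]2[C@H](O[Si](C)(C)C(C)(C)C)C1)(c1ccccc1)c1ccccc1 | intermediate
34 | C11 (dimethylamino)methyl lactone (Mannich base, both C11 epimers, not isolated) | CC(C)(C)[Si](OC/C1=C/CC/C(CO[Si](CC)(CC)CC)=C\[C@H]2OC(=O)C(CN(C)C)[C@@H]2[C@H](O[Si](C)(C)C(C)(C)C)C1)(c1ccccc1)c1ccccc1 | intermediate
35 | C11 (trimethylammonio)methyl lactone iodide (not isolated) | CC(C)(C)[Si](OC/C1=C/CC/C(CO[Si](CC)(CC)CC)=C\[C@H]2OC(=O)C(C[N+](C)(C)C)[C@@H]2[C@H](O[Si](C)(C)C(C)(C)C)C1)(c1ccccc1)c1ccccc1.[I-] | intermediate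
36 | α-methylene lactone with C8, C14 and C15 silyl ethers | CC(C)(C)[Si](OC/C1=C/CC/C(CO[Si](CC)(CC)CC)=C\[C@H]2OC(=O)C(=C)[C@@H]2[C@H](O[Si](C)(C)C(C)(C)C)C1)(c1ccccc1)c1ccccc1 | intermediate
37 | C15 alcohol of the α-methylene lactone | CC(C)(C)[Si](OC/C1=C/CC/C(CO)=C\[C@H]2OC(=O)C(=C)[C@@H]2[C@H](O[Si](C)(C)C(C)(C)C)C1)(c1ccccc1)c1ccccc1 | intermediate
38 | C15 acetate with C8 and C14 silyl ethers | CC(C)(C)[Si](OC/C1=C/CC/C(COC(C)=O)=C\[C@H]2OC(=O)C(=C)[C@@H]2[C@H](O[Si](C)(C)C(C)(C)C)C1)(c1ccccc1)c1ccccc1 | intermediate
39 | 8,14-diol 15-acetate | OC/C1=C/CC/C(COC(C)=O)=C\[C@H]2OC(=O)C(=C)[C@@H]2[C@H](O)C1 | intermediate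
40 | target: (6R,7R,8R) 15-acetoxy-8-hydroxy-14-(methacryloyloxy)germacra-1(10),4,11(13)-trien-6,12-olide, both ring alkenes ring-cis (E) | C=C(C)C(=O)OC/C1=C/CC/C(COC(C)=O)=C\[C@H]2OC(=O)C(=C)[C@@H]2[C@H](O)C1 | target

## Step count and least certain steps

Total: 26 steps. Longest linear sequence: 22 steps (steps 1–6 and 11–26, from 1); the boronate branch (steps 7–10) adds four.

**Step 3 (key step).** The most likely failure is that no panel enzyme combines syn selectivity with the required absolute sense on this substrate. Reduction could also be slower than ester hydrolysis and decarboxylation in buffer, since the 4-methoxybenzyl ether and the succinate arm both demand space in the active site. The fallback replaces the enzyme by an auxiliary-controlled aldol; it sets out from 2 and returns at 9. Alkylation of 2 with bromoacetaldehyde diethyl acetal (NaH, DMF) gives 1-[(2,2-diethoxyethoxy)methyl]-4-methoxybenzene F1, and mild aqueous acid gives [(4-methoxybenzyl)oxy]acetaldehyde F2. The succinate imide (S)-4-benzyl-3-(4-methoxy-4-oxobutanoyl)-1,3-oxazolidin-2-one F3 is made from the lithiated oxazolidinone and methyl 4-chloro-4-oxobutanoate. Its boron enolate (Bu2BOTf, iPr2NEt) adds to F2 in an Evans syn aldol to give the syn adduct F4, which has the same C6/C7 arrangement as 6. LiOH/H2O2 then removes the auxiliary and the methyl ester, and acidification closes the lactone to 9.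

**Step 11.** The aldehyde's own facial preference opposes the reagent here, so the chair with the C2 chain equatorial may compete. That would give the ring-trans alkene together with 8S; the hindered boronate may also add slowly. The fallback pairs the reagent and substrate preferences and then inverts C8; it sets out from 16 and 14 and returns at 21. With (+)-sparteine, 16 gives the enantiomeric lithiated carbamate F5 and, through boronate complex F6, the (3S)-allylboronate F7. Addition of F7 to 11 through its axial chair gives borate F8 and, after work-up, the 8S alcohol F9 with the same C9/C2-cis alkene. Mitsunobu reaction of F9 with chloroacetic acid (PPh3, diisopropyl azodicarboxylate) gives the inverted 8R chloroacetate F10, and thiourea with NaHCO3 in ethanol releases 21 without basic conditions that would translactonise.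

**Step 18.** Intermolecular olefination to cyclic dimers and oligomers can outrun closure of the ten-membered ring, and the amine base can erode the C6 configuration of the α-acyloxy aldehyde. The fallback avoids base and never lets the aldehyde accumulate; it sets out from 24 and returns at 29. DDQ converts 24 into the iodo alcohol F11. Heating F11 with two equivalents of allyl (triphenylphosphoranylidene)acetate gives the phosphonium iodide F12, which the second equivalent deprotonates to the C4 stabilised ylide F13. Slow Dess–Martin oxidation of F13 at high dilution (pyridine buffer) generates the ylide aldehyde F14, which closes by intramolecular Wittig reaction to 29.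

**Step 26.** Over-acylation at the C8 hydroxyl or acyl migration could accompany the primary acylation. The fallback replaces rate selection by enzyme selection; it sets out from 39 and returns at 40. Immobilised Candida antarctica lipase B with vinyl methacrylate in tert-butyl methyl ether at 30 °C should acylate only the primary C14 hydroxyl; no new compound is involved.

## Further compounds

F1 | step 3 | 1-[(2,2-diethoxyethoxy)methyl]-4-methoxybenzene | CCOC(COCc1ccc(OC)cc1)OCC
F2 | step 3 | [(4-methoxybenzyl)oxy]acetaldehyde | O=CCOCc1ccc(OC)cc1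
F3 | step 3 | (S)-4-benzyl-3-(4-methoxy-4-oxobutanoyl)-1,3-oxazolidin-2-one | COC(=O)CCC(=O)N1[C@@H](Cc2ccccc2)COC1=O
F4 | step 3 | methyl (3S,4S)-3-{[(4S)-4-benzyl-2-oxo-1,3-oxazolidin-3-yl]carbonyl}-4-hydroxy-5-[(4-methoxybenzyl)oxy]pentanoate | COC(=O)C[C@H](C(=O)N1[C@@H](Cc2ccccc2)COC1=O)[C@H](O)COCc1ccc(OC)cc1
F5 | step 11 | (1R)-3-[(tert-butyldimethylsilyl)oxy]-1-lithiopropyl N,N-diisopropylcarbamate, as its (+)-sparteine complex | CC(C)N(C(C)C)C(=O)O[C@H]([Li])CCO[Si](C)(C)C(C)(C)C
F6 | step 11 | lithium boronate complex of F5 with 14 (enantiomer of 18) | CC(C)N(C(C)C)C(=O)O[C@@H](CCO[Si](C)(C)C(C)(C)C)[B-]1(OC(C)(C)C(C)(C)O1)C(=C)CO[Si](c1ccccc1)(c1ccccc1)C(C)(C)C.[Li+]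
F7 | step 11 | (3S)-allylboronate (enantiomer of 19) | CC(C)(C)[Si](C)(C)OCC[C@H](B1OC(C)(C)C(C)(C)O1)C(=C)CO[Si](c1ccccc1)(c1ccccc1)C(C)(C)C
F8 | step 11 | pinacol borate ester of F9 | COc1ccc(COC[C@H]2OC(=O)C[C@@H]2[C@@H](OB3OC(C)(C)C(C)(C)O3)C/C(CO[Si](c3ccccc3)(c3ccccc3)C(C)(C)C)=C\CCO[Si](C)(C)C(C)(C)C)cc1
F9 | step 11 | C8 epimer of 21 (8S alcohol, C9 and C2 cis) | COc1ccc(COC[C@H]2OC(=O)C[C@@H]2[C@@H](O)C/C(CO[Si](c3ccccc3)(c3ccccc3)C(C)(C)C)=C\CCO[Si](C)(C)C(C)(C)C)cc1
F10 | step 11 | C8 chloroacetate of 21 (8R) | COc1ccc(COC[C@H]2OC(=O)C[C@@H]2[C@H](OC(=O)CCl)C/C(CO[Si](c3ccccc3)(c3ccccc3)C(C)(C)C)=C\CCO[Si](C)(C)C(C)(C)C)cc1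
F11 | step 18 | C5 alcohol C3 iodide (24 without the 4-methoxybenzyl group) | OC[C@H]1OC(=O)C[C@@H]1[C@H](O[Si](C)(C)C(C)(C)C)C/C(CO[Si](c1ccccc1)(c1ccccc1)C(C)(C)C)=C\CCI
F12 | step 18 | C4 triphenylphosphonium iodide (allyl ester) | OC[C@H]1OC(=O)C[C@@H]1[C@H](O[Si](C)(C)C(C)(C)C)C/C(CO[Si](c1ccccc1)(c1ccccc1)C(C)(C)C)=C\CCC(C(=O)OCC=C)[P+](c1ccccc1)(c1ccccc1)c1ccccc1.[I-]
F13 | step 18 | C4 stabilised triphenylphosphorane with C5 alcohol | OC[C@H]1OC(=O)C[C@@H]1[C@H](O[Si](C)(C)C(C)(C)C)C/C(CO[Si](c1ccccc1)(c1ccccc1)C(C)(C)C)=C\CCC(C(=O)OCC=C)=P(c1ccccc1)(c1ccccc1)c1ccccc1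
F14 | step 18 | C4 stabilised triphenylphosphorane with C5 aldehyde | O=C[C@H]1OC(=O)C[C@@H]1[C@H](O[Si](C)(C)C(C)(C)C)C/C(CO[Si](c1ccccc1)(c1ccccc1)C(C)(C)C)=C\CCC(C(=O)OCC=C)=P(c1ccccc1)(c1ccccc1)c1ccccc1
F0 | step 26 | none | none
A1 | alternative 1 | achiral ten-membered 6,8-dione with ring-cis C1=C10 and C4=C5, C14 tert-butyldiphenylsilyl ether and C15 tert-butyldimethylsilyl ether | O=C1CC(=O)C/C(CO[Si](c2ccccc2)(c2ccccc2)C(C)(C)C)=C\CC/C(CO[Si](C)(C)C(C)(C)C)=C\1
A2 | alternative 2 | protected 11,13-dihydro germacranolide core: 6,12-lactone, C8 tert-butyldimethylsilyl ether, C14 4-methoxybenzyl ether, C15 tert-butyldiphenylsilyl ether | COc1ccc(COC/C2=C/CC/C(CO[Si](c3ccccc3)(c3ccccc3)C(C)(C)C)=C\[C@H]3OC(=O)C[C@@H]3[C@H](O[Si](C)(C)C(C)(C)C)C2)cc1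
A3 | alternative 3 | ten-membered C14 allyl ester with the 6,12-lactone, C8 tert-butyldimethylsilyl ether and C15 tert-butyldiphenylsilyl ether | C=CCOC(=O)/C1=C/CC/C(CO[Si](c2ccccc2)(c2ccccc2)C(C)(C)C)=C\[C@H]2OC(=O)C[C@@H]2[C@H](O[Si](C)(C)C(C)(C)C)C1
A4 | alternative 3 | D-arabinose (open-chain form) | O=C[C@@H](O)[C@H](O)[C@H](O)CO
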